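The numbers come from no measurement; the result is computed.

Free enzyme runs a ping-pong cycle, and the three flasks differ in how the charge goes in.

the same everywhere: free enzyme 9.3 µM; time 2.5 d

| flask | starting material | second substrate | remark |
|---|---|---|---|
| Thursday's | 0.093 M (fed, over 25 h) | 0.372 M | all else is in the flask from the start; the feed brings no volume worth counting |
| Sunday's | 0.093 M | 0.372 M (fed, over 25 h) | all else is in the flask from the start; the feed brings no volume worth counting |
| Monday's | 0.093 M | 0.372 M | everything together at the start |

    crystals ⇌ first product, rate k1*(cs1 - [first product]) while solid is left; crystals form when [first product] > cs1 (cs1 = 21 mM, k1 = 11 h⁻¹)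
    first complex → loaded enzyme + first product (k2 = 330 h⁻¹)
    starting material + free enzyme ⇌ first complex (K3 = 59 M⁻¹, k3 = 1.7 × 10⁵ M⁻¹ h⁻¹)
    second complex → free enzyme + target (k4 = 400 h⁻¹)
    second substrate + loaded enzyme ⇌ second complex (K5 = 5.3 M⁻¹, k5 = 11000 M⁻¹ h⁻¹)

- first product is meant together with its crystals
- solid, in amounts per volume of the solution: crystals
- run time (Thursday's): 2.5 d

- the flask with the highest amount of target, in percent of the starting material charged ("all alike" if they lie within 1.5 percentage points) (Thursday's / Sunday's / Monday's / all alike)
- final target, as a percentage of the starting material charged, in Thursday's
- final target, as a percentage of the starting material charged, in Sunday's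
- final target, as a percentage of the starting material charged, in Monday's

I reckon in turns of the enzyme. Enzyme charge times run time, divided by the charge of starting material, is the turn allowance 21.6 s, and the fraction converted is about this allowance over the mean turn time (reciprocal turnover frequency).

Can the enzyme finish at all? With the half-saturation terms struck out, a turn takes 19.9 s, so the allowance covers 1.09 charges, which is barely enough.

What do those terms cost? The Michaelis constants are 0.203 of the starting-material charge and 0.605 of the second-substrate charge. A turn at full charge therefore takes 27.6 s. At a fraction 0.7 converted, it takes 33.9 s. The mean of these gives 70.3% for Monday's, which stands close to the fraction I assumed.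

What does a feed cost? In Sunday's, second substrate enters 12.3 times faster than the enzyme uses it, so its level rises almost in step with time. Averaging the turn rate over the feed loses 8.20% of the charge, which leaves Sunday's near 62.1%. I expect Thursday's to lose less because the starting-material term of the turn is smaller than the second-substrate term. My order is Monday's, Thursday's, Sunday's.

The forecast says Monday's, with 67.8%, 65.5% and 72.3% for Thursday's, Sunday's and Monday's, on the ground that “withholding the second substrate costs most”. It has the same order as mine, but my Monday's figure is lower, and so is my Sunday's.

The simulation gives Monday's, with 67.7%, 65.5% and 72.4% in the same order, so the forecast held. Monday's result implies a mean turn of 29.8 s, longer than the allowance; Monday's still has 28% of its starting material unbound at 2.50 d, and its target stands at 100% at 25.0 d.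

Sunday's neighbour with 0.15 M of second substrate has the same allowance. Its turns of 35.6 s at charge and 43.9 s at a fraction 0.5 converted give 54.3% before any cost of feeding. The computed flask gives 47.3%.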